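A direct plan would build the ring A/ring C chromone first and attach ring B last. Pentamethoxybenzene A1 would be lithiated and acylated with a methoxyacetyl Weinreb amide, one ortho methyl ether would be removed with BCl3, and an amide acetal would close the ring to 3,5,6,7,8-pentamethoxychromone A2. A2 would then be arylated at C2–H with 5-bromo-1,3-diisopropoxy-2-methoxybenzene A3 under palladium catalysis, and BCl3 would free the three hydroxyls.
Its weakest steps would be:
- the C2–H arylation joining A2 and A3: the only convergent bond would rest on a reaction not shown for 3-alkoxychromones and on a hindered, electron-rich bromide;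
- the metalation and acylation of the fully substituted arene A1: two lithiations, a methylation and a demethylation would be spent on adding one oxygen and one acyl group;
- the borylation–bromination sequence to A3: three steps would serve only to place one halogen.

The new route would disconnect ring A itself. Its four contiguous oxygenated carbons C5–C8 match dimethyl squarate, and C4a/C8a are the C5=C6 bond of a 2-aryl-3-methoxy-4-pyranone that already holds ring B, O1 and the 3-methoxy group. Thermal ring expansion of the squarate–pyranone adduct would close ring A, create the chromone bicycle and deliver the para-related C5/C8 oxygens as a hydroquinone, whose two hydroxyls are told apart by the hydrogen bond from 5-OH to the C4 carbonyl. No aryl group is joined to C2 of a chromone, no fully substituted arene is metalated and acylated, and ring B needs no halogen: it enters as a benzoyl chloride.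

Key step: step 7

Assumption: methyl 3,5-dihydroxy-4-methoxybenzoate (methyl 4-O-methylgallate) is taken as a commercial starting material.
Remark: 15 is drawn as the C6-linked adduct; a C5-linked regioisomer from step 6 would give the same hydroquinone 18 in step 7, so the main route does not depend on the site of metalation.

Step 1
Reactants: 1 N,2-dimethoxy-N-methylacetamide; 2 ethynylmagnesium bromide
Product: 5 (E)-1-methoxy-4-[methoxy(methyl)amino]but-3-en-2-one, via bromomagnesium hemiaminal alkoxide 3 (not isolated), via 1-methoxybut-3-yn-2-one 4 (not isolated)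
Conditions: HC≡CMgBr (1.3 equiv, 0.5 M in THF), THF, 0 °C → rt; then sat. aq NH4Cl, rt, 2 h
Reagents that add atoms: none
Why: The chelated magnesium adduct 3 takes up only one acetylide and collapses to ynone 4 on quenching (Weinreb ketone synthesis), and the N,O-dimethylhydroxylamine set free at that moment adds to the terminal ynone in an aza-Michael reaction to give the thermodynamically preferred (E)-enaminone; no stereocentre is kept.

Step 2
Reactants: 6 methyl 3,5-dihydroxy-4-methoxybenzoate
Product: 7 methyl 3,5-bis(benzyloxy)-4-methoxybenzoate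
Conditions: BnBr (2.4 equiv), K2CO3 (3 equiv), DMF, 60 °C
Reagents that add atoms: benzyl bromide, BrCc1ccccc1
Why: Williamson O-benzylation of both phenols; the benzyl ethers should survive the base, acid, organomagnesium and thermal steps and leave by hydrogenolysis at the end.

Step 3
Reactants: 7 methyl 3,5-bis(benzyloxy)-4-methoxybenzoate
Product: 8 3,5-bis(benzyloxy)-4-methoxybenzoic acid
Conditions: LiOH·H2O (3 equiv), THF/MeOH/H2O, 50 °C; then 1 M HCl
Reagents that add atoms: lithium hydroxide, [Li+].[OH-]
Why: Saponification of the methyl ester, with no other base-sensitive group present.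

Step 4
Reactants: 8 3,5-bis(benzyloxy)-4-methoxybenzoic acid
Product: 9 3,5-bis(benzyloxy)-4-methoxybenzoyl chloride
Conditions: (COCl)2 (1.5 equiv), DMF (cat.), CH2Cl2, 0 °C → rt; evaporated and used crude
Reagents that add atoms: oxalyl chloride, ClC(=O)C(=O)Cl
Why: Acid chloride formation through the chloroiminium species from DMF and oxalyl chloride; aryl benzyl and methyl ethers are inert to it.

Step 5
Reactants: 5 (E)-1-methoxy-4-[methoxy(methyl)amino]but-3-en-2-one (2.1 equiv); 9 3,5-bis(benzyloxy)-4-methoxybenzoyl chloride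
Product: 12 2-[3,5-bis(benzyloxy)-4-methoxyphenyl]-3-methoxy-4H-pyran-4-one, via lithium dienolate 10 (not isolated), via aminovinyl 1,3-diketone 11 (not isolated)
Conditions: 5, LiN(SiMe3)2 (2.1 equiv), THF, −78 °C; 9 (1.0 equiv), −78 → −40 °C; aq NH4Cl; crude 11, CF3CO2H (3 equiv), CH2Cl2, 0 °C → rt
Reagents that add atoms: none
Why: C1 is the only enolisable position of 5, so its chelated (Z)-lithium enolate is C-acylated by 9 to a 1,3-diketone (enolate acylation), and acid then lets the aryl ketone enol oxygen add to the aminovinyl carbon and expel N,O-dimethylhydroxylamine, closing the 4-pyranone (acid-mediated cyclisation of an acylated β-heteroatom-substituted enone to a γ-pyrone); the stereocentre of 11 is lost.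

Step 6
Reactants: 12 2-[3,5-bis(benzyloxy)-4-methoxyphenyl]-3-methoxy-4H-pyran-4-one; 13 dimethyl squarate (3,4-dimethoxycyclobut-3-ene-1,2-dione)
Product: 15 2-[3,5-bis(benzyloxy)-4-methoxyphenyl]-6-(1-hydroxy-2,3-dimethoxy-4-oxocyclobut-2-en-1-yl)-3-methoxy-4H-pyran-4-one (racemic), via 6-pyranonylmagnesium chloride 14 (not isolated)
Conditions: (2,2,6,6-tetramethylpiperidin-1-yl)MgCl·LiCl (TMPMgCl·LiCl, 1.2 equiv), THF, −40 °C, 1 h; then 13 (1.3 equiv), −78 → −30 °C; sat. aq NH4Cl
Reagents that add atoms: none
Why: The hindered magnesium amide should remove the most acidic ring hydrogen, C6–H next to O1 at the β end of the enone, without adding to the pyranone (magnesiation with a Knochel–Hauser base), and the pyranonylmagnesium adds 1,2 to one of the two equivalent carbonyl groups of 13 (organometal addition to a squarate ester); the carbinol carbon forms as a racemate and is destroyed in step 7.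

Step 7
Reactants: 15 2-[3,5-bis(benzyloxy)-4-methoxyphenyl]-6-(1-hydroxy-2,3-dimethoxy-4-oxocyclobut-2-en-1-yl)-3-methoxy-4H-pyran-4-one
Product: 18 2-[3,5-bis(benzyloxy)-4-methoxyphenyl]-5,8-dihydroxy-3,6,7-trimethoxy-4H-chromen-4-one, via (Z)-dienylketene 16 (not isolated), via 4aH-chromene-4,5-dione 17 (not isolated)
Conditions: toluene (degassed, dilute), 110 °C, Ar, 2 h
Reagents that add atoms: none
Why: Heating opens the cyclobutenone by conrotatory 4π electrocyclic cleavage of its C1–C4 bond to the dienylketene 16, and the hydroxyl, as the donor on the sp3 carbon, rotates outward, which places the pyranonyl group inward beside the ketene. The ketene carbon then bonds to C5 of the pyranone C5=C6 bond in a thermal disrotatory 6π electrocyclisation that closes ring A as a six-membered carbocycle fused to ring C (17), and enolisation of the C4a hydrogen gives the aromatic hydroquinone 18. The closest known reaction type is the thermal ring expansion of 4-alkenyl-, 4-aryl- and 4-heteroaryl-4-hydroxycyclobutenones made from squarate esters to hydroquinones (Moore rearrangement), known for furyl and thienyl groups. No stereocentre is formed and the one in 15 is destroyed. Regiochemistry needs no control, because C5, C6, C7 and C8 are the four squarate carbons in their original order, C4a and C8a are the pyranone C5 and C6, and an adduct joined through C5 would give the same 18. The step needs only exclusion of oxygen, since 18 is an electron-rich hydroquinone, and a free C–H on the pyranone double bond for the final enolisation, which the substrate provides.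

Step 8
Reactants: 18 2-[3,5-bis(benzyloxy)-4-methoxyphenyl]-5,8-dihydroxy-3,6,7-trimethoxy-4H-chromen-4-one
Product: 19 2-[3,5-bis(benzyloxy)-4-methoxyphenyl]-5-hydroxy-3,6,7,8-tetramethoxy-4H-chromen-4-one
Conditions: MeI (1.1 equiv), K2CO3 (1.1 equiv), acetone (degassed), rt, Ar
Reagents that add atoms: iodomethane, CI
Why: The 5-hydroxyl is held in a hydrogen bond to the C4 carbonyl and is the less reactive phenol, so one equivalent of MeI with a weak base should methylate only the 8-hydroxyl (partial Williamson methylation, as is usual for 5-hydroxyflavones).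

Step 9
Reactants: 19 2-[3,5-bis(benzyloxy)-4-methoxyphenyl]-5-hydroxy-3,6,7,8-tetramethoxy-4H-chromen-4-one
Product: 20 5,3',5'-trihydroxy-3,6,7,8,4'-pentamethoxyflavone
Conditions: H2 (1 atm), 10% Pd/C, EtOAc/MeOH, rt
Reagents that add atoms: none
Why: Hydrogenolysis of the two benzyl ethers on palladium should leave the methyl ethers and the tetrasubstituted C2=C3 bond of the flavone untouched and give the achiral target (catalytic debenzylation).

**Compound list**
1 | N,2-dimethoxy-N-methylacetamide | COCC(=O)N(C)OC | starting material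
2 | ethynylmagnesium bromide | C#C[Mg]Br | starting material
3 | bromomagnesium 1-methoxy-2-[methoxy(methyl)amino]but-3-yn-2-olate (racemic, collapses on quenching) | COCC(O[Mg]Br)(C#C)N(C)OC | intermediate (not isolated)
4 | 1-methoxybut-3-yn-2-one | COCC(=O)C#C | intermediate (not isolated)
5 | (E)-1-methoxy-4-[methoxy(methyl)amino]but-3-en-2-one | COCC(=O)/C=C/N(C)OC | intermediate
6 | methyl 3,5-dihydroxy-4-methoxybenzoate | COC(=O)c1cc(O)c(OC)c(O)c1 | starting material
7 | methyl 3,5-bis(benzyloxy)-4-methoxybenzoate | COC(=O)c1cc(OCc2ccccc2)c(OC)c(OCc2ccccc2)c1 | intermediate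
8 | 3,5-bis(benzyloxy)-4-methoxybenzoic acid | OC(=O)c1cc(OCc2ccccc2)c(OC)c(OCc2ccccc2)c1 | intermediate
9 | 3,5-bis(benzyloxy)-4-methoxybenzoyl chloride | ClC(=O)c1cc(OCc2ccccc2)c(OC)c(OCc2ccccc2)c1 | intermediate
10 | lithium (1Z,3E)-1-methoxy-4-[methoxy(methyl)amino]buta-1,3-dien-2-olate | [Li+].CO/C=C(\[O-])/C=C/N(C)OC | intermediate (not isolated)
11 | (E)-1-[3,5-bis(benzyloxy)-4-methoxyphenyl]-2-methoxy-5-[methoxy(methyl)amino]pent-4-ene-1,3-dione (racemic at C2, enolisable) | CON(C)/C=C/C(=O)C(OC)C(=O)c1cc(OCc2ccccc2)c(OC)c(OCc2ccccc2)c1 | intermediate (not isolated)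
12 | 2-[3,5-bis(benzyloxy)-4-methoxyphenyl]-3-methoxy-4H-pyran-4-one | COc1c(-c2cc(OCc3ccccc3)c(OC)c(OCc3ccccc3)c2)occc1=O | intermediate
13 | dimethyl squarate (3,4-dimethoxycyclobut-3-ene-1,2-dione) | COC1=C(OC)C(=O)C1=O | starting material
14 | {6-[3,5-bis(benzyloxy)-4-methoxyphenyl]-5-methoxy-4-oxo-4H-pyran-2-yl}magnesium chloride (LiCl complex) | COc1c(-c2cc(OCc3ccccc3)c(OC)c(OCc3ccccc3)c2)oc([Mg]Cl)cc1=O | intermediate (not isolated)
15 | 2-[3,5-bis(benzyloxy)-4-methoxyphenyl]-6-(1-hydroxy-2,3-dimethoxy-4-oxocyclobut-2-en-1-yl)-3-methoxy-4H-pyran-4-one (racemic) | COC1=C(OC)C(O)(c2cc(=O)c(OC)c(-c3cc(OCc4ccccc4)c(OC)c(OCc4ccccc4)c3)o2)C1=O | intermediate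
16 | 2-[3,5-bis(benzyloxy)-4-methoxyphenyl]-6-[(1Z)-1-hydroxy-2,3-dimethoxy-4-oxobuta-1,3-dien-1-yl]-3-methoxy-4H-pyran-4-one | O=C=C(OC)/C(OC)=C(/O)c1cc(=O)c(OC)c(-c2cc(OCc3ccccc3)c(OC)c(OCc3ccccc3)c2)o1 | intermediate (not isolated)
17 | 2-[3,5-bis(benzyloxy)-4-methoxyphenyl]-8-hydroxy-3,6,7-trimethoxy-4aH-chromene-4,5-dione (racemic at C4a) | O=C1C(OC)=C(OC)C(O)=C2OC(c3cc(OCc4ccccc4)c(OC)c(OCc4ccccc4)c3)=C(OC)C(=O)C12 | intermediate (not isolated)
18 | 2-[3,5-bis(benzyloxy)-4-methoxyphenyl]-5,8-dihydroxy-3,6,7-trimethoxy-4H-chromen-4-one | COc1c(OC)c(O)c2oc(-c3cc(OCc4ccccc4)c(OC)c(OCc4ccccc4)c3)c(OC)c(=O)c2c1O | intermediate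
19 | 2-[3,5-bis(benzyloxy)-4-methoxyphenyl]-5-hydroxy-3,6,7,8-tetramethoxy-4H-chromen-4-one | COc1c(OC)c(OC)c2oc(-c3cc(OCc4ccccc4)c(OC)c(OCc4ccccc4)c3)c(OC)c(=O)c2c1O | intermediate
20 | 5,3',5'-trihydroxy-3,6,7,8,4'-pentamethoxyflavone | COc1c(O)cc(-c2oc3c(OC)c(OC)c(OC)c(O)c3c(=O)c2OC)cc1O | target

Total step count: 9.
Longest linear sequence: 8 steps (from 6 through steps 2 to 9).

Steps most likely to fail:

1. Step 6. The metalated pyranone may add in conjugate fashion to unmetalated 12, may open its ring, or may add too slowly to the squarate carbonyl. The fallback sets out from 12 and makes the carbanion at C5 by halogen–magnesium exchange instead of deprotonation. 12 would be iodinated with I2 and pyridine in CH2Cl2 (conjugate addition of pyridine at C6, iodination of the enolate, elimination) to 2-[3,5-bis(benzyloxy)-4-methoxyphenyl]-5-iodo-3-methoxy-4H-pyran-4-one F1. Exchange with iPrMgCl·LiCl at −40 °C and addition to 13 would give the C5-linked adduct 2-[3,5-bis(benzyloxy)-4-methoxyphenyl]-5-(1-hydroxy-2,3-dimethoxy-4-oxocyclobut-2-en-1-yl)-3-methoxy-4H-pyran-4-one F2 (racemic). Heating F2 as in step 7 would close ring A from the other side and come back to the route at 18.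

2. Step 7. The hydroquinone may be oxidised to the 5,8-quinone during or after heating, or the hydroxy dienylketene may be diverted before it cyclises. The fallback sets out from 15 and moves the differentiation of the two para oxygens in front of the ring expansion. The tertiary alcohol would be methylated (MeI, Ag2O, MeCN, rt) to 2-[3,5-bis(benzyloxy)-4-methoxyphenyl]-3-methoxy-6-(1,2,3-trimethoxy-4-oxocyclobut-2-en-1-yl)-4H-pyran-4-one F3 (racemic). Heating F3 in toluene would give a monophenol that cannot form a quinone and already carries the 8-methoxy group, so it comes back at 19 and step 8 is not needed. This fallback requires the C6-linked adduct as drawn.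

3. Step 5. The lithium enolate may be acylated on oxygen instead of carbon, or the diketone may be acylated a second time. The fallback sets out from 9 and forms the same carbon–carbon bond by aldol addition and oxidation. 9 would be reduced with LiAlH(OtBu)3 in THF at −78 °C to 3,5-bis(benzyloxy)-4-methoxybenzaldehyde F4. Addition of the lithium dienolate 10 to F4 would give (E)-5-[3,5-bis(benzyloxy)-4-methoxyphenyl]-5-hydroxy-4-methoxy-1-[methoxy(methyl)amino]pent-1-en-3-one F5 (mixture of racemic diastereomers). Oxidation of F5 with Dess–Martin periodinane would come back at 11, which is closed to 12 by the acid treatment of step 5.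

Further compounds
F1 | step 6 | 2-[3,5-bis(benzyloxy)-4-methoxyphenyl]-5-iodo-3-methoxy-4H-pyran-4-one | COc1c(-c2cc(OCc3ccccc3)c(OC)c(OCc3ccccc3)c2)occ(I)c1=O
F2 | step 6 | 2-[3,5-bis(benzyloxy)-4-methoxyphenyl]-5-(1-hydroxy-2,3-dimethoxy-4-oxocyclobut-2-en-1-yl)-3-methoxy-4H-pyran-4-one (racemic) | COC1=C(OC)C(O)(c2coc(-c3cc(OCc4ccccc4)c(OC)c(OCc4ccccc4)c3)c(OC)c2=O)C1=O
F3 | step 7 | 2-[3,5-bis(benzyloxy)-4-methoxyphenyl]-3-methoxy-6-(1,2,3-trimethoxy-4-oxocyclobut-2-en-1-yl)-4H-pyran-4-one (racemic) | COC1=C(OC)C(OC)(c2cc(=O)c(OC)c(-c3cc(OCc4ccccc4)c(OC)c(OCc4ccccc4)c3)o2)C1=O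
F4 | step 5 | 3,5-bis(benzyloxy)-4-methoxybenzaldehyde | O=Cc1cc(OCc2ccccc2)c(OC)c(OCc2ccccc2)c1
F5 | step 5 | (E)-5-[3,5-bis(benzyloxy)-4-methoxyphenyl]-5-hydroxy-4-methoxy-1-[methoxy(methyl)amino]pent-1-en-3-one (mixture of racemic diastereomers) | CON(C)/C=C/C(=O)C(OC)C(O)c1cc(OCc2ccccc2)c(OC)c(OCc2ccccc2)c1
A1 | direct plan | pentamethoxybenzene | COc1cc(OC)c(OC)c(OC)c1OC
A2 | direct plan | 3,5,6,7,8-pentamethoxy-4H-chromen-4-one | COc1coc2c(OC)c(OC)c(OC)c(OC)c2c1=O
A3 | direct plan | 5-bromo-1,3-diisopropoxy-2-methoxybenzene | COc1c(OC(C)C)cc(Br)cc1OC(C)C
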